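Take the three earlier runs and the flask as charged, and look for one thing: whether single product is still gaining at the asked time.

| flask | substrate | coupling partner | capture agent | scavenger | remark | time |
|---|---|---|---|---|---|---|
| zeta | 0.22 M | 0.66 M | 0.011 M | 0.074 M | run made earlier |  |
| epsilon | 0.22 M | 0.66 M | 0.011 M | 0.17 M | run made earlier |  |
| beta | 0.22 M | 0.66 M | 0.017 M | 0.11 M | run made earlier |  |
| flask | 0.22 M | 0.660 M | 0.0110 M | 0.110 M |  | 5.0 min |

| run | time / min | substrate / % | single product / % | double product / % |
|---|---|---|---|---|
| zeta | 1.33 | 32.1 | 46.5 | 16.5 |
| zeta | 2.50 | 19.0 | 47.7 | 29.9 |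
| zeta | 4.00 | 11.5 | 44.5 | 38.4 |
| zeta | 5.00 | 10.5 | 41.2 | 41.8 |
| zeta | 6.00 | 8.4 | 40.0 | 45.3 |
| epsilon | 0.500 | 58.6 | 34.7 | 4.7 |
| epsilon | 0.833 | 45.1 | 42.4 | 9.8 |
| epsilon | 1.50 | 31.3 | 48.3 | 18.5 |
| epsilon | 3.00 | 16.8 | 47.2 | 31.8 |
| epsilon | 6.00 | 8.4 | 39.1 | 47.3 |
| beta | 1.33 | 32.6 | 46.7 | 17.1 |
| beta | 2.50 | 19.5 | 45.6 | 26.9 |
| beta | 4.00 | 12.0 | 42.4 | 37.1 |
| beta | 5.00 | 9.7 | 41.0 | 42.4 |
| beta | 6.00 | 7.8 | 39.1 | 45.4 |

(each reading ± 0.5 percentage points)



* substrate at 5.0 min, in percent of the substrate charged
* single product at 5.0 min, in percent of the substrate charged
* double product at 5.0 min, in percent of the substrate charged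

What do you want from the readings? One number, 0.462: the follow-on factor (selectivity factor), how fast a percent of single product goes on to double product, per percent of substrate going to single product.

Where does it come from? In the epsilon run, from 1.50 min to 3.00 min, double product gains 13 percentage points while substrate loses 14 points. Multiply that ratio by mean c(substrate) over mean c(single product). It is a reading and carries the scatter.

What does it tell you? If both steps need the coupling partner, c(coupling partner) cancels. Making over using is then c(substrate) divided by the factor times c(single product).

And at the asked time? Zeta and beta, averaged at 5.00 min, give 10.1% substrate and 41.1% single product. Making over using is then 0.532, so I reckon that single product in the flask is falling by then.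

But the scavenger differs. Does that spoil it? Zeta at 0.074 M and epsilon at 0.17 M both read 8.4% substrate at 6.00 min, so I keep those averages.

And the missing material? At 5.00 min the zeta readings, with the flask's capture agent, fall 6.50% short of the charge, which leaves me 42.3% double product for the flask.

The forecast says “neither the scavenger nor the capture agent much affects the main kinetics” and gives 10% substrate, 41.2% single product and 43% double product, a little more double product than mine.

The flask gives 9.87% substrate, 42.3% single product and 42.8% double product, all within the forecast's margins.

coupling partner + single product → double product + released group (k = 0.0150 /M/s); single product + capture agent → trapped intermediate (k = 0.180 /M/s); coupling partner + released group ⇌ idle adduct, settled at all times (K = 270 /M); substrate + coupling partner → single product + released group (k = 0.0320 /M/s); scavenger + released group → scavenged by-product (k = 0.180 /M/s) From these amounts the factor puts making over using at 0.505, and the net rates in the flask at 5.00 min give 0.494, so single product is made at about half the rate it is used up. The neighbour flask charged with 0.055 M of substrate holds 0.659% substrate and 13.2% single product at 5.00 min, so the factor gives it 0.108, and it stands at 74.1% double product.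

The data are calculated on assumed constants; the scatter is artificial.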